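All runs are simulated with constants of no real substance, and the scatter is random.

The pitfall in a straight run of readings is to take its slope for a rate that lasts, though the stock of starting material that feeds it falls.

| setting | midnight | noon | ash | birch | maple |
|---|---|---|---|---|---|
| starting material | 0.30 M | 0.30 M | 0.30 M | 0.30 M | 0.30 M |
| protic impurity | 0.045 M | 0.068 M | 0.0900 M | 0.0900 M | 0.0900 M |
| catalyst | 12 mol% | 12 mol% | 12 mol% | 12 mol% | 12 mol% |
| temperature | 55 °C | 75 °C | 60 °C | 75 °C | 90 °C |
| remark | run made earlier | run made earlier |  |  |  |
| time |  |  | 5.0 min | 5.0 min | 5.0 min |

- midnight (time / min: target / %): 0.500: 0; 1.00: 0.4; 1.50: 0.6; 2.50: 1.1; 3.00: 2.1; 4.00: 2.0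
- noon (time / s: target / %): 10.0: 0.4; 20.0: 1.0; 30.0: 1.3; 40.0: 2.0; 80.0: 3.7; 120: 6.4

(readings scatter by 0.5 percentage points)

- the flask that comes out highest in amount of target, in percent of the starting material charged, or "all alike" when all lie within 1.5 percentage points (ash / birch / maple / all alike)
- target at the end, in percent of the starting material charged, ash
- target at the end, in percent of the starting material charged, birch
- target at the end, in percent of the starting material charged, maple

- the numbers in the tables scatter by 0.5 percentage points (one standard deviation)

We therefore compare two times: the time given, and the filling time, the inverse of k, where k is the initial rate of target per starting material. Their ratio is the filling number n. Our zero of the scale is the plain case, in which starting material goes to target and nowhere else, so the target fraction is one minus exp(−n).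

The last readings give 0.00500 /min at 55 °C and 0.0320 /min at 75 °C, each carrying the scatter of 0.5 percentage points. The impurity differed too, but we assume that it leaves k alone, so we read the whole factor as temperature: k doubles every 7.47 degrees.

Over 5.0 min, n is then 0.0398 in ash, 0.160 in birch and 0.644 in maple. Our plain case thus gives 3.90 %, 14.8 % and 47.5 %, with maple highest.

The forecast also chose maple, but with 7 %, 18 % and 40 %, which is higher than ours in birch and lower in maple, and it noted: “Both curves are straight, with no induction or visible catalyst death”.

The simulation gives maple, with 3.55 %, 11.8 % and 23.9 %.

    starting material ⇌ target (K = 18.0, k = 0.120 /min, Ea = 92.0 kJ/mol, ΔH = −13.0 kJ/mol)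
    target + catalyst ⇌ isomer of the product + catalyst, rate k2*[catalyst]*[target] forward; the back reaction follows from the equilibrium constant (K = 0.540, k = 0.160 /M/min, Ea = 76.0 kJ/mol, ΔH = 33.0 kJ/mol)
    isomer of the product + catalyst ⇌ starting material + catalyst, rate k3*[catalyst]*[isomer of the product] forward; the back reaction follows from the equilibrium constant (k = 0.950 /M/min, Ea = 71.0 kJ/mol)
    starting material + protic impurity → quenched substrate (k = 0.700 /M/min, Ea = 52.0 kJ/mol)
    (constants at 90 °C)

Part of the shortfall in maple comes from starting material falling back to isomer of the product, together with the short time given: maple gives 23.9 % of target as it stands, 39.3 % without that falling back, and 45.6 % at ten times the time. Maple held 29.9 % of its starting material after 2.50 min and 11.4 % after 5.00 min, so we multiply n by the mean stock. Simpson's weighting of start, middle and end gives 24.8 % of target. Ash read at 12 min held 62.0 % of its starting material; its n, scaled to that time and multiplied by the mean of start and end, gives 7.73 % of target, and that flask held 7.67 % of target.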